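If reagent stands in excess, I reckon a flask by one time. Summer and dawn charge reagent at 5.00 times the substrate, so turning the whole charge into single product takes 20.0 % of the reagent.

| flask | substrate | reagent | temperature | remark | time |
|---|---|---|---|---|---|
| beta | 0.045 M | 0.16 M | 85 °C | run made earlier |  |
| theta | 0.070 M | 0.16 M | 102 °C | run made earlier |  |
| epsilon | 0.032 M | 0.24 M | 85 °C | run made earlier |  |
| summer | 0.032 M | 0.160 M | 90 °C |  | 30 h |
| dawn | 0.032 M | 0.160 M | 115 °C |  | 30 h |

| run | time / h | substrate / % | tetra adduct / % | tris adduct / % | bis adduct / % | single product / % |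
|---|---|---|---|---|---|---|
| beta | 2.00 | 88 | 0 | 1 | 0 | 5 |
| beta | 3.00 | 84 | 0 | 1 | 3 | 0 |
| beta | 4.00 | 83 | 2 | 0 | 0 | 1 |
| beta | 6.00 | 68 | 2 | 4 | 2 | 4 |
| beta | 10.0 | 65 | 1 | 2 | 0 | 6 |
| beta | 15.0 | 60 | 4 | 3 | 1 | 9 |
| beta | 25.0 | 57 | 0 | 3 | 0 | 15 |
| theta | 1.50 | 80 | 0 | 1 | 0 | 5 |
| theta | 3.00 | 70 | 0 | 5 | 0 | 6 |
| theta | 6.00 | 67 | 5 | 0 | 2 | 17 |
| theta | 8.00 | 65 | 0 | 0 | 2 | 20 |
| theta | 12.0 | 56 | 0 | 0 | 1 | 28 |
| theta | 15.0 | 59 | 1 | 0 | 1 | 28 |
| epsilon | 5.00 | 76 | 0 | 0 | 0 | 6 |
| epsilon | 10.0 | 66 | 0 | 2 | 0 | 10 |
| epsilon | 15.0 | 55 | 3 | 0 | 2 | 20 |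
| epsilon | 20.0 | 53 | 1 | 0 | 2 | 20 |
| epsilon | 25.0 | 47 | 0 | 2 | 1 | 22 |

(scatter of a reading: 2 percentage points)

- the numbers in the tables scatter by 2 percentage points (one standard deviation)
- a reading of substrate is of its free form alone

- which of these there is most of at the end, counted by the substrate in it, summer (tetra adduct / tris adduct / substrate / bis adduct / single product)
- which of these there is most of at the end, counted by the substrate in it, dawn (tetra adduct / tris adduct / substrate / bis adduct / single product)
- amount of the one of these that there is most of at the end, in percent of the substrate charged, summer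
- amount of the one of these that there is most of at the end, in percent of the substrate charged, dawn

My ladder has three rungs. On the first, beta's balance lacks 20.0 % at 6.00 h and 25.0 % at 25.0 h, while hotter theta lacks 11.0 % at 15.0 h, less than beta. So I count free substrate and this gap as one pool, with the free share read from the runs.

On the second rung, beta's 15 % of single product at 25.0 h gives 154 h. This is the drain time, the time in which the pool falls by a factor e, a pseudo-first-order lifetime. Theta gives 45.7 h. Epsilon gives 101 h, so beta over epsilon reads 1.52 beside a reagent ratio of 1.50, though these two runs differ in their substrate charge as well and each figure rests on one scattered reading.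

On the third rung stand the adducts: theta's last tetra adduct reading is 1 %, within the scatter of 2 percentage points.

Taking the logarithm of the drain time as straight in temperature, I get 108 h for summer, so 24.3 % drains. With a free share of 71.4 %, I reckon summer at 54.1 % of substrate, more than the drained part, so I name substrate for summer. Stretched past theta, I reckon dawn's drain time at 18.0 h, so 81.0 % drains, shared between single product and its adducts. The drained part is more than the pool left in dawn, so I name single product for dawn.

The forecast, holding that “Single product is the real outlet”, names substrate at 52 % (44 % to 60 %) for summer and single product at 76 % (52 % to 90 %) for dawn, below my drained figure.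

Summer gives substrate at 51.5 %, and dawn gives single product at 74.2 %.

    substrate + reagent → single product + by-product (k = 0.0865 L mol⁻¹ h⁻¹, Ea = 81.0 kJ mol⁻¹)
    reagent + single product → bis adduct + by-product (k = 0.00669 L mol⁻¹ h⁻¹, Ea = 85.0 kJ mol⁻¹)
    reagent + bis adduct → tris adduct + by-product (k = 0.0906 L mol⁻¹ h⁻¹, Ea = 87.0 kJ mol⁻¹)
    reagent + tris adduct → tetra adduct + by-product (k = 0.177 L mol⁻¹ h⁻¹, Ea = 79.0 kJ mol⁻¹)
    substrate ⇌ dormant form (K = 0.430, k = 0.0897 h⁻¹, Ea = 118 kJ mol⁻¹, ΔH = −44.0 kJ mol⁻¹)
    (constants at 90 °C)

In dawn, single product and its three adducts sum to 82.8 %, against my drained 81.0 %. The neighbour flask is dawn with 20.0 equiv of reagent. Scaling by reagent, I reckon its drain time at 4.51 h, so its 30 h spans 6.65 drain times, and my reckoning leaves 0.129 % of the pool. The neighbour flask holds 0.053 % of substrate and 0.00924 % of dormant form, with 53.4 % of single product and 39.9 % of tetra adduct.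

The readings are calculated with made-up constants, noise included.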